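**Retrosynthetic overview**
- The target comes from O7-selective methylation of 2-(2,4-dimethoxyphenyl)-5,7-dihydroxy-8-methoxychromen-4-one; the 5-hydroxyl is held back by its hydrogen bond to the C4 carbonyl.
- Ring A is disconnected at C6–C7 by an intramolecular Claisen reaction on a finished ring C: a 4-pyranone with acetyl on C3 (becomes C5 and C6) and CH(OMe)CO2Me on C2 (becomes C8 and C7).
- Structural feature used: the oxygens on C5, C7 and C8a of ring A sit on alternate carbons (acylphloroglucinol pattern), and the C8a–O1 bond already exists in the pyranone, so ring A can only close to the 5,7,8-pattern.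
- The pyranone comes from vinylic substitution of a 2-methylsulfanyl group by the enolate of methyl methoxyacetate; the 2-methylsulfanylpyranone comes from O-cyclisation of an aroylacetyl ketene dithioacetal built from acetylacetone, CS2, MeI and 2,4-dimethoxybenzoyl chloride.
- Ring order: ring B is bought, ring C is closed in step 3, ring A is closed last in step 5.

Key step: step 5

Assumption: compound 8 is made and used as the racemate, because its only stereocentre becomes the planar C8 of ring A in step 5; flavone numbering is used for ring atoms throughout.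

**Step 1**
Reactants: 1 acetylacetone (pentane-2,4-dione); 2 carbon disulfide
Product: 3 3-[bis(methylsulfanyl)methylidene]pentane-2,4-dione
Conditions: K2CO3 (2.2 equiv), DMF, 0 °C to rt; then MeI (2.2 equiv), rt
Reagents that add atoms: iodomethane, CI
Why: Deprotonation of the symmetrical 1,3-diketone, addition to CS2 and twofold S-methylation is the standard ketene dithioacetal synthesis and needs no selectivity here.

**Step 2**
Reactants: 3 3-[bis(methylsulfanyl)methylidene]pentane-2,4-dione; 4 2,4-dimethoxybenzoyl chloride
Product: 5 4-[bis(methylsulfanyl)methylidene]-1-(2,4-dimethoxyphenyl)hexane-1,3,5-trione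
Conditions: 3 (2.1 equiv), LiN(SiMe3)2 (2.1 equiv), THF, −78 °C; then 4 (1.0 equiv), −78 to −20 °C; cold 1 M HCl
Reagents that add atoms: none
Why: Kinetic deprotonation of one of the two equivalent acetyl methyl groups, the only enolisable site, and C-acylation of the lithium enolate by the aroyl chloride is a crossed Claisen-type acylation, in which the second equivalent of enolate takes up the proton of the more acidic 1,3-diketone product.

**Step 3**
Reactants: 5 4-[bis(methylsulfanyl)methylidene]-1-(2,4-dimethoxyphenyl)hexane-1,3,5-trione
Product: 6 3-acetyl-6-(2,4-dimethoxyphenyl)-2-(methylsulfanyl)-4H-pyran-4-one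
Conditions: camphor-10-sulfonic acid (0.1 equiv), toluene, 80 °C, N2 sweep
Reagents that add atoms: none
Why: The enol oxygen of the aroylacetyl unit should add to the acid-activated ketene dithioacetal carbon and methanethiol is lost (6-endo-trig addition–elimination, the usual closure to 2-methylsulfanyl-4-pyranones and -chromones), any other oxygen-to-carbon pairing giving a four-membered ring.

**Step 4**
Reactants: 6 3-acetyl-6-(2,4-dimethoxyphenyl)-2-(methylsulfanyl)-4H-pyran-4-one; 7 methyl methoxyacetate
Product: 8 methyl 2-[3-acetyl-6-(2,4-dimethoxyphenyl)-4-oxo-4H-pyran-2-yl]-2-methoxyacetate (racemic)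
Conditions: 7 (2.2 equiv), LiN(iPr)2 (2.2 equiv), THF, −78 °C; then 6, −78 to −40 °C; cold 1 M HCl
Reagents that add atoms: none
Why: C2 of 6 is the β-carbon of a vinylogous thioester activated by both the ring ketone and the 3-acetyl group, so the ester enolate should add there and expel methanethiolate (nucleophilic vinylic substitution by addition–elimination), the second equivalent of enolate removing the acidic methine hydrogen of the product, whose new stereocentre forms racemic and is erased in step 5.

**Step 5**
Reactants: 8 methyl 2-[3-acetyl-6-(2,4-dimethoxyphenyl)-4-oxo-4H-pyran-2-yl]-2-methoxyacetate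
Product: 10 2-(2,4-dimethoxyphenyl)-5,7-dihydroxy-8-methoxy-4H-chromen-4-one, via chromenetrione tautomer 9 (not isolated)
Conditions: LiN(iPr)2 (3.3 equiv), THF (0.02 M), −78 to 25 °C; then 1 M HCl
Reagents that add atoms: none
Why: The first equivalent of LiN(iPr)2 removes the methine hydrogen between ring C and the ester and a second equivalent then metalates the acetyl methyl group, as in the formation of 1,3-diketone dianions; this terminal carbanion adds to the ester carbonyl, methoxide leaves, and trione 9 gives up a C6 hydrogen and enolises to the aromatic 5,7-diol. The closest known reaction type is the intramolecular Claisen (Dieckmann-type) cyclisation of pyranone-masked poly-β-carbonyl esters to resorcinol rings, and acylation of diketone dianions by metal salts of β-keto esters indicates that a carbanion of this strength attacks an ester whose α-carbon is already ionised. Ring A closes in the 6-exo-trig mode, the C2=C3 bond of the pyranone holding the nucleophilic and electrophilic carbons cis to each other. No stereocentre is formed, and the one present in 8 becomes the planar C8. The step needs attack of the acetyl methyl carbon on the ester and on no other carbonyl group, which the substrate secures because every other pairing would give a four-membered ring, and the 5,7,8-pattern is fixed because O1 is bonded to C8a before ring A exists.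

**Step 6**
Reactants: 10 2-(2,4-dimethoxyphenyl)-5,7-dihydroxy-8-methoxy-4H-chromen-4-one
Product: 11 5-hydroxy-2',4',7,8-tetramethoxyflavone (2-(2,4-dimethoxyphenyl)-5-hydroxy-7,8-dimethoxy-4H-chromen-4-one)
Conditions: Me2SO4 (1.05 equiv), K2CO3 (1.2 equiv), acetone, reflux
Reagents that add atoms: dimethyl sulfate, COS(=O)(=O)OC
Why: The 7-hydroxyl is the vinylogous-acid hydroxyl para to the C4 carbonyl and is ionised by K2CO3, whereas the 5-hydroxyl is tied up in a hydrogen bond to that carbonyl, so one equivalent of dimethyl sulfate should alkylate O7 only (Williamson ether synthesis).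

**Compound list**
1 | acetylacetone (pentane-2,4-dione) | CC(=O)CC(C)=O | starting material
2 | carbon disulfide | S=C=S | starting material
3 | 3-[bis(methylsulfanyl)methylidene]pentane-2,4-dione | CC(=O)C(=C(SC)SC)C(C)=O | intermediate
4 | 2,4-dimethoxybenzoyl chloride | COc1ccc(C(Cl)=O)c(OC)c1 | starting material
5 | 4-[bis(methylsulfanyl)methylidene]-1-(2,4-dimethoxyphenyl)hexane-1,3,5-trione | CC(=O)C(=C(SC)SC)C(=O)CC(=O)c1ccc(OC)cc1OC | intermediate
6 | 3-acetyl-6-(2,4-dimethoxyphenyl)-2-(methylsulfanyl)-4H-pyran-4-one | CSC1=C(C(C)=O)C(=O)C=C(O1)c1ccc(OC)cc1OC | intermediate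
7 | methyl methoxyacetate | COCC(=O)OC | starting material
8 | methyl 2-[3-acetyl-6-(2,4-dimethoxyphenyl)-4-oxo-4H-pyran-2-yl]-2-methoxyacetate (racemic) | COC(=O)C(OC)C1=C(C(C)=O)C(=O)C=C(O1)c1ccc(OC)cc1OC | intermediate
9 | 2-(2,4-dimethoxyphenyl)-8-methoxy-4H-chromene-4,5,7(6H,8H)-trione (racemic, formed as its enolate, not isolated) | COC1C(=O)CC(=O)C2=C1OC(=CC2=O)c1ccc(OC)cc1OC | intermediate
10 | 2-(2,4-dimethoxyphenyl)-5,7-dihydroxy-8-methoxy-4H-chromen-4-one | COc1ccc(-c2cc(=O)c3c(O)cc(O)c(OC)c3o2)c(OC)c1 | intermediate
11 | 5-hydroxy-2',4',7,8-tetramethoxyflavone | COc1ccc(-c2cc(=O)c3c(O)cc(OC)c(OC)c3o2)c(OC)c1 | target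

**Total step count:** 6
**Longest linear sequence:** 6 steps (1 → 3 → 5 → 6 → 8 → 10 → 11)

**Steps most likely to fail**

Step 5. Ionisation of the side-chain methine puts the ester into a delocalised anion, so ring closure of the doubly metalated species may be too slow, and intermolecular condensation or opening of ring C may take over. The fallback replaces the acidic hydrogen by a second, removable ester and sets out from 6. The sodium salt of dimethyl 2-methoxypropanedioate (NaH, DMF, 0 to 60 °C) should displace the methylsulfanyl group to give dimethyl 2-[3-acetyl-6-(2,4-dimethoxyphenyl)-4-oxo-4H-pyran-2-yl]-2-methoxypropanedioate F1. This compound has no hydrogen between ring C and the esters, so NaH (2.2 equiv, THF, 0 °C to rt) can only enolise the acetyl methyl group. Claisen closure onto one of the two equivalent, non-enolisable esters should give methyl 2-(2,4-dimethoxyphenyl)-5-hydroxy-8-methoxy-4,7-dioxo-7,8-dihydro-4H-chromene-8-carboxylate F2 (racemic). NaOMe in MeOH at rt should then remove the methoxycarbonyl group from the quaternary C8 as dimethyl carbonate (retro-Claisen cleavage driven by aromatisation), and the fallback rejoins the route at 10.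

Step 4. The basic ester enolate may take a proton from the acetyl methyl group of 6, or condense with itself, in place of conjugate addition at C2. The fallback uses a neutral nucleophile and a cationic acceptor and sets out from 7 and 6. Compound 7 is converted with LiN(iPr)2 and Me3SiCl (THF, −78 °C) into the silyl ketene acetal [(1,2-dimethoxyethenyl)oxy]trimethylsilane F3 (mixture of double-bond isomers). Me3SiOSO2CF3 (0.2 equiv, CH2Cl2, −78 to 0 °C) turns 6 into 3-acetyl-6-(2,4-dimethoxyphenyl)-2-(methylsulfanyl)-4-[(trimethylsilyl)oxy]pyrylium trifluoromethanesulfonate F4. F3 should add at the sulfur-bearing C2 of F4 (Mukaiyama-type addition), and loss of the methylsulfanyl group as its silyl sulfide restores the pyranone, so the fallback rejoins the route at 8.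

Step 2. The acyl chloride may be lost to O-acylation of the enolate and to further acylation of the diketonate product, and the enolate may add to the ketene dithioacetal carbon of unreacted 3. The fallback forms the same C–C bond by aldol addition and sets out from 3. Compound 3 is added to LiN(SiMe3)2 (1.05 equiv, THF, −78 °C) and trapped at once with 2,4-dimethoxybenzaldehyde, a fast addition that leaves no acidic product, to give 3-[bis(methylsulfanyl)methylidene]-6-(2,4-dimethoxyphenyl)-6-hydroxyhexane-2,4-dione F5 (racemic). Oxidation of this β-hydroxy ketone with 2-iodoxybenzoic acid (EtOAc, 75 °C), which should leave the thioethers untouched, rejoins the route at 5.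

**Further compounds**
F1 | step 5 | dimethyl 2-[3-acetyl-6-(2,4-dimethoxyphenyl)-4-oxo-4H-pyran-2-yl]-2-methoxypropanedioate | COC(=O)C(OC)(C(=O)OC)C1=C(C(C)=O)C(=O)C=C(O1)c1ccc(OC)cc1OC
F2 | step 5 | methyl 2-(2,4-dimethoxyphenyl)-5-hydroxy-8-methoxy-4,7-dioxo-7,8-dihydro-4H-chromene-8-carboxylate (racemic) | COC(=O)C1(OC)C(=O)C=C(O)C2=C1OC(=CC2=O)c1ccc(OC)cc1OC
F3 | step 4 | [(1,2-dimethoxyethenyl)oxy]trimethylsilane (mixture of double-bond isomers) | COC=C(OC)O[Si](C)(C)C
F4 | step 4 | 3-acetyl-6-(2,4-dimethoxyphenyl)-2-(methylsulfanyl)-4-[(trimethylsilyl)oxy]pyrylium trifluoromethanesulfonate | CSc1[o+]c(cc(O[Si](C)(C)C)c1C(C)=O)-c1ccc(OC)cc1OC.[O-]S(=O)(=O)C(F)(F)F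
F5 | step 2 | 3-[bis(methylsulfanyl)methylidene]-6-(2,4-dimethoxyphenyl)-6-hydroxyhexane-2,4-dione (racemic) | CC(=O)C(=C(SC)SC)C(=O)CC(O)c1ccc(OC)cc1OC
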